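**Retrosynthetic overview**
1. The angelate (Yamaguchi), the C14 hydroxyl (SeO2 on the Δ1(10) methyl), the C13 methylene (Eschenmoser) and the trans-2,3-diol (α′-hydroxylation and OH-directed reduction of a C2 enone made by allylic oxidation) are added late to a 13-nor spiro lactone.
2. The lactone ring O–C8–C7–C11–C12 comes from CBS reduction of a C8 cyclopentenone carrying a CH2CO2Me arm on C7, lactonisation and hydrogenation; the Δ1(10) alkene comes from dehydration of a C10 tertiary alcohol.
3. Key disconnection: the spiro-cyclopentenone and the C10 carbinol arise together from a 6/6-fused cross-conjugated cyclohexadienone by photochemical ring contraction in aqueous acid (C6–C10 broken, C6–C5 made).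
4. Enabling feature: spiro atom C5 lies between sp2 C10 of the cyclohexene and a cyclopentane (C5–C6–C7–C8–C9) with its oxygen at C8 and its only carbon branch at C7. Re-inserting C10 between C5 and C6 gives the dienone ring C8(=O)–C7=C6–C10(quaternary)–C5=C9, whose C7 alkyl group steers the cyclopropane opening to the spiro product.
5. Ring order: cyclohexane (purchased) → six-membered enone/dienone ring (asymmetric Michael/Robinson annulation with MVK, α′-alkylation, DDQ) → cyclopentane (ring contraction) → γ-lactone.

Key step: step 6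

Remark: positions are numbered as in the spirovetivane skeleton (C5 spiro atom; C6–C9 the rest of the cyclopentane; C1–C4 and C10 the rest of the cyclohexene; C11–C13 the lactone carbons with C13 the exocyclic CH2; C14 the CH2O carbon on C10; C15 the methyl on C4), and 2,6-dimethylcyclohexanone is taken as the commercial cis/trans mixture because both isomers give the same imine/enamine.

**Step 1**
Reactants: 1 2,6-dimethylcyclohexanone; 2 (R)-1-phenylethylamine
Product: 3 N-[(1R)-1-phenylethyl]-2,6-dimethylcyclohexan-1-imine (isomer mixture)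
Conditions: TsOH (cat.), PhMe, reflux, Dean–Stark
Reagents that add atoms: none
Why: Acid-catalysed ketimine condensation with azeotropic removal of water; the ring stereocentres are labile through imine–enamine tautomerism and the auxiliary centre is untouched.

**Step 2**
Reactants: 3 imine; 4 methyl vinyl ketone
Product: 6 (2S)-2,6-dimethyl-2-(3-oxobutyl)cyclohexan-1-one (mixture at C6), via Michael-adduct imine 5 (not isolated)
Conditions: THF, 40 °C; then 20% aq. AcOH, rt
Reagents that add atoms: water, O
Why: Deracemising Michael addition of a chiral imine: the secondary enamine tautomer adds to the enone through a compact aza-ene-like transition state on the face away from the phenyl group, and by the established sense of this reaction ((S)-amine gives the (R) quaternary centre with 2-methylcyclohexanone) the (R)-amine should set the future C10 as S; mild acid hydrolysis frees the ketone and returns the auxiliary.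

**Step 3**
Reactants: 6 diketone
Product: 7 (4aS,8S)-4a,8-dimethyl-4,4a,5,6,7,8-hexahydronaphthalen-2(3H)-one
Conditions: NaOMe, MeOH, reflux
Reagents that add atoms: none
Why: Second stage of the Robinson annulation (intramolecular aldol condensation); methoxide equilibrates the γ-stereocentre (future C4) so that its methyl sits equatorial, trans to the angular methyl, as in 6α-methyl-Δ4-3-keto steroids.

**Step 4**
Reactants: 7 octalone; 8 methyl bromoacetate
Product: 10 methyl 2-[(4aS,8S)-4a,8-dimethyl-2-oxo-2,3,4,4a,5,6,7,8-octahydronaphthalen-3-yl]acetate (C3 epimers), via lithium dienolate 9 (not isolated)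
Conditions: LDA, THF, −78 °C; then 8, DMPU, −78 → −20 °C
Reagents that add atoms: none
Why: Kinetic deprotonation of the enone at the α′-carbon gives the cross-conjugated dienolate, which is C-alkylated by the reactive α-halo ester (enolate alkylation); the new centre is removed in step 5.

**Step 5**
Reactants: 10 alkylated octalone
Product: 11 methyl 2-[(4aS,8S)-4a,8-dimethyl-2-oxo-2,4a,5,6,7,8-hexahydronaphthalen-3-yl]acetate
Conditions: DDQ, dioxane, reflux
Reagents that add atoms: none
Why: DDQ dehydrogenation of a Δ4-3-ketone-type enone under neutral conditions goes through the kinetic α′-dienol and hydride abstraction from the ring CH2 next to the quaternary carbon (future C6), giving the cross-conjugated dienone without touching either stereocentre.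

**Step 6**
Reactants: 11 cross-conjugated dienone
Product: 12 methyl 2-[(5R,6S,10S)-6-hydroxy-6,10-dimethyl-2-oxospiro[4.5]dec-3-en-3-yl]acetate (spirovetivane positions: C8 ketone, C6=C7 alkene, C10 carbinol)
Conditions: hν (medium-pressure Hg lamp, Pyrex), 45% aq. AcOH, N2, rt
Reagents that add atoms: water, O
Why: Type A photorearrangement of a 4,4-disubstituted cyclohexa-2,5-dienone in aqueous acid: excitation and C6–C5 (β,β′) bonding give a strained bicyclo[3.1.0]hexenyl zwitterion in which C6 bridges C5 and C10, and after O-protonation the cyclopropylcarbinyl cation cleaves C6–C10, so the ring C5–C6–C7–C8–C9–C10 contracts to the cyclopentenone C5–C6–C7–C8–C9 while C10 is expelled as a tertiary cation and hydrated. The closest known reaction type is the conversion of 4a-methyl-5,6,7,8-tetrahydronaphthalen-2(4aH)-ones into 6-hydroxyspiro[4.5]dec-3-en-2-ones on irradiation in 45% aqueous acetic acid. The only ring closed is the cyclopentenone, by bonding of C6 to C5 across the dienone (a three-membered ring first, formally a disrotatory closure of the 3-oxidopentadienyl unit) followed by cyclopropane opening, a net 1,2-shift of C6 from C10 to C5. The spiro centre C5 is controlled by the quaternary centre C10: C6 stays on the ring face opposite the C10 methyl, which is trans to the C4 methyl, so C6 ends cis to the C4 methyl as in the target; C10 should be hydrated with inversion (axial OH) and is erased in step 9. The step needs cleavage of C6–C10 and not of C5–C10 (which would give a hydroazulenone): the alkyl arm on C7 stabilises positive charge at C7 and C9 is unsubstituted, the 2-alkyl versus 4-alkyl rule of these dienones.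

**Step 7**
Reactants: 12 spiro hydroxy enone
Product: 14 (4S,5R,8R,10S)-10-hydroxy-13-norspirovetiv-6-en-12,8-olide, via allylic hydroxy ester 13 (not isolated)
Conditions: (S)-Me-CBS (20 mol %), catecholborane, PhMe, −78 °C; MeOH quench; then PPTS (cat.), PhH, 50 °C
Reagents that add atoms: none
Why: Corey–Bakshi–Shibata reduction, in which the catalyst treats the α-substituted alkenyl side (C7) as the large group and should deliver hydride to the face that gives the (8R) alcohol with its oxygen syn to C10 (reagent control, because the spiro centre is too remote to bias the ketone reliably); the allylic γ-hydroxy ester then closes to the γ-lactone under mild acid.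

**Step 8**
Reactants: 14 ene-lactone
Product: 15 (4S,5R,7R,8R,10S)-10-hydroxy-13-norspirovetivan-12,8-olide
Conditions: H2 (3 atm), 5% Rh/Al2O3, EtOAc, rt
Reagents that add atoms: none
Why: Heterogeneous syn-hydrogenation on the convex face of the bicyclic ene-lactone (the face of H8, away from the lactone oxygen and the C10 substituents) should set C7 with H7 cis to H8, giving the cis-fused lactone; rhodium is chosen over palladium to avoid hydrogenolysis of the allylic C8–O bond.

**Step 9**
Reactants: 15 hydroxy lactone
Product: 16 (4S,5R,7R,8R)-13-norspirovetiv-1(10)-en-12,8-olide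
Conditions: SOCl2, pyridine, 0 °C
Reagents that add atoms: none
Why: E2 dehydration via the chlorosulfite: the axial C10 hydroxyl (chair with both methyls equatorial) has an anti-periplanar ring hydrogen only at C1, which favours the endocyclic Δ1(10) alkene, and the non-ionising conditions avoid a Wagner–Meerwein return to a decalin.

**Step 10**
Reactants: 16 alkene lactone
Product: 17 (4S,5R,7R,8R)-2-oxo-13-norspirovetiv-1(10)-en-12,8-olide
Conditions: Rh2(cap)4 (1 mol %), t-BuOOH (5 equiv), CH2Cl2, rt
Reagents that add atoms: tert-butyl hydroperoxide, CC(C)(C)OO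
Why: Dirhodium caprolactamate-catalysed allylic oxidation (allylic C–H abstraction, peroxide trapping, loss of tert-butanol); C2 is the only ring allylic CH2 because C5 is quaternary, so the 1(10)-en-2-one should form regioselectively.

**Step 11**
Reactants: 17 enone lactone
Product: 19 (3S,4R,5R,7R,8R)-3-hydroxy-2-oxo-13-norspirovetiv-1(10)-en-12,8-olide, via potassium dienolate 18 (not isolated)
Conditions: KHMDS (1.05 equiv), THF, −78 °C; then 2-(phenylsulfonyl)-3-phenyloxaziridine, −78 °C; AcOH quench
Reagents that add atoms: 2-(phenylsulfonyl)-3-phenyloxaziridine, O=S(=O)(c1ccccc1)N1OC1c1ccccc1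
Why: Kinetic α′-enolisation of the enone (its α′-H is more acidic than the lactone α-H) and Davis oxaziridine hydroxylation; oxygen should be delivered to C3 anti to the adjacent pseudo-axial C4 methyl, giving the 3,4-trans product.

**Step 12**
Reactants: 19 α′-hydroxy enone
Product: 20 (2S,3S,4R,5R,7R,8R)-2,3-dihydroxy-13-norspirovetiv-1(10)-en-12,8-olide
Conditions: NaBH(OAc)3, MeCN–AcOH, −20 °C
Reagents that add atoms: none
Why: Hydroxyl-directed triacetoxyborohydride reduction: the C3–O-bound boron hydride delivers hydride intramolecularly to the C3–O face of the C2 carbonyl, so the new C2 hydroxyl should be trans to the C3 hydroxyl (1,2-reduction, lactone untouched).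

**Step 13**
Reactants: 20 diol
Product: 21 (2S,3S,4R,5R,7R,8R)-2,3-bis(triethylsilyloxy)-13-norspirovetiv-1(10)-en-12,8-olide
Conditions: TESOTf, 2,6-lutidine, CH2Cl2, −78 → 0 °C
Reagents that add atoms: triethylsilyl triflate, CC[Si](CC)(CC)OS(=O)(=O)C(F)(F)F
Why: Standard silylation of both secondary alcohols to mask them for the enolate, oxidation and acylation steps; no stereocentre is affected.

**Step 14**
Reactants: 21 bis-silyl ether
Product: 25 (2S,3S,4R,5R,7R,8R)-2,3-bis(triethylsilyloxy)spirovetiva-1(10),11(13)-dien-12,8-olide, via lithium lactone enolate 22 (not isolated), via Mannich base 23 (not isolated), via methiodide 24 (not isolated)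
Conditions: LDA, THF, −78 °C; CH2=NMe2+ I−, −78 °C → rt; MeI, MeOH, rt; aq. NaHCO3, CH2Cl2
Reagents that add atoms: Eschenmoser's salt, C[N+](C)=C.[I-]
Why: α-Methylenation of the lactone by Mannich reaction of its lithium enolate with Eschenmoser's salt, N-methylation and base-induced elimination of trimethylamine; the C11 centre is destroyed and C7 is not enolisable.

**Step 15**
Reactants: 25 α-methylene lactone
Product: 26 (2S,3S,4R,5R,7R,8R)-14-hydroxy-2,3-bis(triethylsilyloxy)spirovetiva-1(10),11(13)-dien-12,8-olide
Conditions: SeO2 (0.5 equiv), t-BuOOH, CH2Cl2, rt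
Reagents that add atoms: tert-butyl hydroperoxide, CC(C)(C)OO; selenium dioxide (sub-stoichiometric oxygen carrier), O=[Se]=O
Why: Selenium dioxide allylic hydroxylation (ene reaction then [2,3]-sigmatropic shift) oxidises the allylic carbon on the more substituted end of the trisubstituted alkene, and since C5 is quaternary that is only C14; the electron-poor methylene lactone should not react.

**Step 16**
Reactants: 26 allylic alcohol; 27 angelic acid
Product: 29 (2S,3S,4R,5R,7R,8R)-14-[(2Z)-2-methylbut-2-enoyloxy]-2,3-bis(triethylsilyloxy)spirovetiva-1(10),11(13)-dien-12,8-olide, via mixed anhydride 28 (not isolated)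
Conditions: 27, 2,4,6-Cl3C6H2COCl, Et3N, PhMe, rt; then 26, PhMe, 75 °C (no DMAP)
Reagents that add atoms: none
Why: Yamaguchi esterification through the mixed anhydride without DMAP, the protocol used to acylate alcohols with angelic acid while largely keeping the (Z)-geometry; the primary allylic alcohol is the only free hydroxyl.

**Step 17**
Reactants: 29 bis-silyl angelate
Product: 30 (2S,3S,4R,5R,7R,8R)-2,3-dihydroxy-14-[(2Z)-2-methylbut-2-enoyloxy]spirovetiva-1(10),11(13)-dien-12,8-olide (target)
Conditions: HF·pyridine, THF–pyridine, 0 °C → rt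
Reagents that add atoms: none
Why: Fluoride cleavage of the two triethylsilyl ethers under mildly acidic conditions that should leave the angelate, the allylic ester and the α-methylene lactone untouched.

**Compound list**
1 | 2,6-dimethylcyclohexanone (cis/trans mixture) | CC1CCCC(C)C1=O | starting material
2 | (R)-1-phenylethylamine | C[C@@H](N)c1ccccc1 | starting material
3 | N-[(1R)-1-phenylethyl]-2,6-dimethylcyclohexan-1-imine (isomer mixture) | CC1CCCC(C)C1=N[C@H](C)c1ccccc1 | intermediate
4 | methyl vinyl ketone | CC(=O)C=C | starting material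
5 | Michael-adduct imine, 4-[(1S)-1,3-dimethyl-2-{[(1R)-1-phenylethyl]imino}cyclohexyl]butan-2-one | CC(=O)CC[C@]1(C)CCCC(C)C1=N[C@H](C)c1ccccc1 | intermediate
6 | (2S)-2,6-dimethyl-2-(3-oxobutyl)cyclohexan-1-one (mixture at C6) | CC(=O)CC[C@]1(C)CCCC(C)C1=O | intermediate
7 | (4aS,8S)-4a,8-dimethyl-4,4a,5,6,7,8-hexahydronaphthalen-2(3H)-one | O=C1C=C2[C@@H](C)CCC[C@@]2(C)CC1 | intermediate
8 | methyl bromoacetate | COC(=O)CBr | starting material
9 | lithium cross-conjugated dienolate of 7 | [Li+].[O-]C=1C=C2[C@@H](C)CCC[C@@]2(C)CC=1 | intermediate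
10 | methyl 2-[(4aS,8S)-4a,8-dimethyl-2-oxo-2,3,4,4a,5,6,7,8-octahydronaphthalen-3-yl]acetate (C3 epimers) | O=C1C=C2[C@@H](C)CCC[C@@]2(C)CC1CC(=O)OC | intermediate
11 | methyl 2-[(4aS,8S)-4a,8-dimethyl-2-oxo-2,4a,5,6,7,8-hexahydronaphthalen-3-yl]acetate | O=C1C=C2[C@@H](C)CCC[C@@]2(C)C=C1CC(=O)OC | intermediate
12 | methyl 2-[(5R,6S,10S)-6-hydroxy-6,10-dimethyl-2-oxospiro[4.5]dec-3-en-3-yl]acetate | O=C1C[C@@]2(C=C1CC(=O)OC)[C@@](C)(O)CCC[C@@H]2C | intermediate
13 | methyl 2-[(2R,5R,6S,10S)-2,6-dihydroxy-6,10-dimethylspiro[4.5]dec-3-en-3-yl]acetate | O[C@@H]1C[C@@]2(C=C1CC(=O)OC)[C@@](C)(O)CCC[C@@H]2C | intermediate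
14 | (4S,5R,8R,10S)-10-hydroxy-13-norspirovetiv-6-en-12,8-olide | O=C1CC2=C[C@]3(C[C@H]2O1)[C@@](C)(O)CCC[C@@H]3C | intermediate
15 | (4S,5R,7R,8R,10S)-10-hydroxy-13-norspirovetivan-12,8-olide | O=C1C[C@H]2C[C@]3(C[C@H]2O1)[C@@](C)(O)CCC[C@@H]3C | intermediate
16 | (4S,5R,7R,8R)-13-norspirovetiv-1(10)-en-12,8-olide | O=C1C[C@H]2C[C@]3(C[C@H]2O1)C(C)=CCC[C@@H]3C | intermediate
17 | (4S,5R,7R,8R)-2-oxo-13-norspirovetiv-1(10)-en-12,8-olide | O=C1C[C@H]2C[C@]3(C[C@H]2O1)C(C)=CC(=O)C[C@@H]3C | intermediate
18 | potassium 2,3-enolate of 17 | [K+].O=C1C[C@H]2C[C@]3(C[C@H]2O1)C(C)=CC([O-])=C[C@@H]3C | intermediate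
19 | (3S,4R,5R,7R,8R)-3-hydroxy-2-oxo-13-norspirovetiv-1(10)-en-12,8-olide | O=C1C[C@H]2C[C@]3(C[C@H]2O1)C(C)=CC(=O)[C@@H](O)[C@@H]3C | intermediate
20 | (2S,3S,4R,5R,7R,8R)-2,3-dihydroxy-13-norspirovetiv-1(10)-en-12,8-olide | O=C1C[C@H]2C[C@]3(C[C@H]2O1)C(C)=C[C@H](O)[C@@H](O)[C@@H]3C | intermediate
21 | (2S,3S,4R,5R,7R,8R)-2,3-bis(triethylsilyloxy)-13-norspirovetiv-1(10)-en-12,8-olide | O=C1C[C@H]2C[C@]3(C[C@H]2O1)C(C)=C[C@H](O[Si](CC)(CC)CC)[C@@H](O[Si](CC)(CC)CC)[C@@H]3C | intermediate
22 | lithium enolate of lactone 21 | [Li+].[O-]C1=C[C@H]2C[C@]3(C[C@H]2O1)C(C)=C[C@H](O[Si](CC)(CC)CC)[C@@H](O[Si](CC)(CC)CC)[C@@H]3C | intermediate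
23 | 11-(dimethylaminomethyl) lactone (Mannich base, C11 epimers) | CN(C)CC1C(=O)O[C@@H]2C[C@@]3(C[C@H]12)C(C)=C[C@H](O[Si](CC)(CC)CC)[C@@H](O[Si](CC)(CC)CC)[C@@H]3C | intermediate
24 | 11-(trimethylammoniomethyl) lactone iodide (methiodide of 23) | C[N+](C)(C)CC1C(=O)O[C@@H]2C[C@@]3(C[C@H]12)C(C)=C[C@H](O[Si](CC)(CC)CC)[C@@H](O[Si](CC)(CC)CC)[C@@H]3C.[I-] | intermediate
25 | (2S,3S,4R,5R,7R,8R)-2,3-bis(triethylsilyloxy)spirovetiva-1(10),11(13)-dien-12,8-olide | C=C1C(=O)O[C@@H]2C[C@@]3(C[C@H]12)C(C)=C[C@H](O[Si](CC)(CC)CC)[C@@H](O[Si](CC)(CC)CC)[C@@H]3C | intermediate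
26 | (2S,3S,4R,5R,7R,8R)-14-hydroxy-2,3-bis(triethylsilyloxy)spirovetiva-1(10),11(13)-dien-12,8-olide | C=C1C(=O)O[C@@H]2C[C@@]3(C[C@H]12)C(CO)=C[C@H](O[Si](CC)(CC)CC)[C@@H](O[Si](CC)(CC)CC)[C@@H]3C | intermediate
27 | angelic acid, (2Z)-2-methylbut-2-enoic acid | C/C=C(/C)C(=O)O | starting material
28 | angelic 2,4,6-trichlorobenzoic anhydride | C/C=C(/C)C(=O)OC(=O)c1c(Cl)cc(Cl)cc1Cl | intermediate
29 | (2S,3S,4R,5R,7R,8R)-14-[(2Z)-2-methylbut-2-enoyloxy]-2,3-bis(triethylsilyloxy)spirovetiva-1(10),11(13)-dien-12,8-olide | C=C1C(=O)O[C@@H]2C[C@@]3(C[C@H]12)C(COC(=O)/C(C)=C\C)=C[C@H](O[Si](CC)(CC)CC)[C@@H](O[Si](CC)(CC)CC)[C@@H]3C | intermediate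
30 | (2S,3S,4R,5R,7R,8R)-2,3-dihydroxy-14-[(2Z)-2-methylbut-2-enoyloxy]spirovetiva-1(10),11(13)-dien-12,8-olide | C=C1C(=O)O[C@@H]2C[C@@]3(C[C@H]12)C(COC(=O)/C(C)=C\C)=C[C@H](O)[C@@H](O)[C@@H]3C | target

**Step count and risks**
Total steps: 17. Longest linear sequence: 17 steps (1 → 30); compounds 2, 4, 8 and 27 are purchased.

Steps most likely to fail:

Step 6. The cyclopropane of the photo-intermediate may open in the other direction (giving a hydroazulenone), and the product cyclopentenone may be consumed by secondary photolysis during the irradiation. The fallback separates the photochemical and the ionic events. Starting from 11, irradiation in anhydrous dioxane should stop at the lumiketone F1 (1,4-shift of C10 from C6 to C9, cyclopropane C5–C9–C10), which is isolated. F1 is then opened in the dark with aqueous HClO4 in AcOH: acid-catalysed homo-conjugate addition of water to the cyclopropyl ketone cleaves the C9–C10 bond that overlaps with the carbonyl. This can only lead to the spiro skeleton and returns to 12.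

Step 7. Hydride delivery to C8 may show poor facial selectivity, because catalyst control could be eroded by the remote spiro centre or by intramolecular delivery from a boron species bound to the C10 hydroxyl. The fallback corrects the configuration by inversion instead of controlling the reduction. Starting from 12, Luche reduction (NaBH4, CeCl3, MeOH) and chromatographic separation give 13, which lactonises as in the route, and the (8S)-hydroxy ester F2. F2 is saponified (LiOH, THF–H2O) to the hydroxy acid F3, and Mitsunobu lactonisation (PPh3, DIAD, THF) closes the ring with inversion at C8, returning to 14.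

Step 16. The angeloyl unit may isomerise from Z to E (to the tiglate) while its carboxyl group is activated. The fallback avoids acyl activation altogether. Starting from 26, Appel bromination (CBr4, PPh3, CH2Cl2, 0 °C) gives the allylic bromide F4. F4 is displaced in an SN2 reaction by caesium angelate F5 (made from 27 and Cs2CO3 in DMF), an O-alkylation in which the (Z)-acid is never converted into an acylating agent, returning to 29.

**Further compounds**
F1 | step 6 | lumiketone of 11 (bicyclo[3.1.0]hex-3-en-2-one; cyclopropane C5–C9–C10, enone C6=C7–C8=O, CH2CO2Me on C7) | O=C1C(CC(=O)OC)=C[C@]23[C@H]1[C@@]2(C)CCC[C@@H]3C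
F2 | step 7 | methyl 2-[(2S,5R,6S,10S)-2,6-dihydroxy-6,10-dimethylspiro[4.5]dec-3-en-3-yl]acetate (C8 epimer of 13) | O[C@H]1C[C@@]2(C=C1CC(=O)OC)[C@@](C)(O)CCC[C@@H]2C
F3 | step 7 | 2-[(2S,5R,6S,10S)-2,6-dihydroxy-6,10-dimethylspiro[4.5]dec-3-en-3-yl]acetic acid | O[C@H]1C[C@@]2(C=C1CC(=O)O)[C@@](C)(O)CCC[C@@H]2C
F4 | step 16 | (2S,3S,4R,5R,7R,8R)-14-bromo-2,3-bis(triethylsilyloxy)spirovetiva-1(10),11(13)-dien-12,8-olide | C=C1C(=O)O[C@@H]2C[C@@]3(C[C@H]12)C(CBr)=C[C@H](O[Si](CC)(CC)CC)[C@@H](O[Si](CC)(CC)CC)[C@@H]3C
F5 | step 16 | caesium angelate | C/C=C(/C)C(=O)[O-].[Cs+]
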